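At 50 min, two chemists disagree about this flask, in which scavenger is fed into substrate, partner and initiator.

| flask | substrate | partner | scavenger | initiator | remark | time |
|---|---|---|---|---|---|---|
| eta | 0.10 M | 0.15 M | 0.10 M (fed, over 15 min) | 10 mM | run made earlier; the fed solution adds 0.20 times the starting volume |  |
| gamma | 0.10 M | 0.15 M | 0.22 M (fed, over 15 min) | 10 mM | run made earlier; the fed solution adds 0.20 times the starting volume |  |
| flask | 0.10 M | 0.150 M | 0.150 M (fed, over 15 min) | 10 mM | the fed solution adds 0.20 times the starting volume | 50 min |

| run | time / min | substrate / % | target / % |
|---|---|---|---|
| eta | 8.00 | 45.2 | 48.0 |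
| eta | 15.0 | 33.5 | 56.4 |
| eta | 25.0 | 24.1 | 64.1 |
| eta | 30.0 | 18.9 | 65.7 |
| eta | 40.0 | 15.3 | 68.1 |
| eta | 50.0 | 11.4 | 68.2 |
| eta | 60.0 | 10.9 | 70.3 |
| gamma | 5.00 | 54.5 | 40.2 |
| gamma | 8.00 | 45.7 | 48.5 |
| gamma | 12.0 | 38.3 | 54.2 |
| gamma | 15.0 | 33.3 | 57.2 |
| gamma | 25.0 | 23.4 | 63.5 |
| gamma | 40.0 | 14.7 | 68.9 |
| gamma | 60.0 | 9.9 | 69.7 |

(standard deviation of a reading: 1 percentage point)

- percent here means substrate units held: one ended chains or self-condensation product counts as two
- what is said of released group includes idle adduct
- amounts are per litre of the starting volume; all of the dose is in the solution fed
- steps thought possible: partner + first chain carrier <-> target + second chain carrier; 2 substrate -> self-condensation product; 2 first chain carrier -> ended chains; initiator -> 2 initiating radical; substrate + initiating radical -> capped initiator + first chain carrier; scavenger + released group -> scavenged by-product; substrate + second chain carrier -> released group + first chain carrier; partner + released group <-> idle adduct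
- the reaction counts as stopped when no species that holds the substrate changes by six tenths of a point or more over the second half of the time

- why nothing more happens at 50 min, or that something still does (it is still moving / all of the substrate has reacted / forward and back rates have come level / the partner has run out first)
- share of the substrate used up at 50 min
- target at 50 min, in percent of the substrate charged

The second chemist reads the target. In the eta run it gains 0.1 percentage points from 40.0 min to 50.0 min, against a scatter of 1 point, so she says forward and back rates have come level and the flask will have stopped.

The first chemist reads the substrate, and her forecast is it is still moving, with conversion 88% (range 86% to 90%) and target 69.3% (range 67.5% to 71%). She lets both runs stand for this flask: “Scavenger supply therefore isn't limiting across this range”.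

My own reckoning takes the substrate's loss as pseudo-first-order with a rate coefficient that may drift in time. Integrated, this gives the fraction of the charge left as exp(-L), where L, the count of e-foldings, is the time integral of that coefficient. The log of the fraction left, averaged over the four readings at 40.0 min and 60.0 min in the two runs, puts L at 2.08 at 50 min. That leaves 12.5% of the substrate, so my conversion is 87.5%, a little under the forecast's central value. From 25.0 min to 50 min the substrate then falls by 11 points by the mean of the readings, which is outside the stopping limit, so I side with the forecast.

The flask gives: it is still moving, conversion 87.5%, target 69.8%.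

    partner + first chain carrier ⇌ target + second chain carrier (K = 0.150, k = 2.45 × 10⁵ L mol⁻¹ s⁻¹)
    2 substrate → self-condensation product (k = 1.41 × 10⁻⁵ L mol⁻¹ s⁻¹)
    2 first chain carrier → ended chains (k = 8.00 × 10⁸ L mol⁻¹ s⁻¹)
    initiator → 2 initiating radical (k = 7.06 × 10⁻⁴ s⁻¹)
    substrate + initiating radical → capped initiator + first chain carrier (k = 1.76 × 10⁶ L mol⁻¹ s⁻¹)
    scavenger + released group → scavenged by-product (k = 0.158 L mol⁻¹ s⁻¹)
    substrate + second chain carrier → released group + first chain carrier (k = 31800 L mol⁻¹ s⁻¹)
    partner + released group ⇌ idle adduct, settled at all times (K = 12.0 L mol⁻¹)

The flask's count at 50 min is 2.08. The main reason the flask's target falls short of the charge is the turning of 2 first chain carrier into ended chains: without that step, target at 50 min goes from 69.8% to 99.6%. The second chemist's level is nearly true of one step, partner + first chain carrier <-> target + second chain carrier, whose backward turnover is 98% of the forward one. As a trial on the neighbour flask with 0.090 M of partner, I hold fixed the flask's count for substrate + initiating radical, 0.194, and scale the rest of L by the partner charge, which gives 1.33; that neighbour's own count is 1.35, with 26% of its substrate left.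

The readings are calculated from invented constants; noise was put on by code.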